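**Retrosynthetic overview**

- Feature: in ring B (C1, C2, C3, C4, C4a, C8a) the oxygens sit on C1 and C4 and the side chain on C2. C1–C4 plus one oxygen therefore map onto a 3-substituted furan, and C4a/C8a onto the two aryne carbons of a symmetric 3,6-dioxygenated benzyne (ring A).
- Target 23 ⇐ 5,8-dimethoxy-1,4-naphthoquinone 21 (oxidative demethylation of ring A, then reduction) ⇐ oxygen-bridged adduct 18 (bridge opened to 1-naphthols, then para-oxidation).
- 18 ⇐ 3,6-dimethoxybenzyne 17 (from silyl triflate 16) + furan ester 8, forming C1–C8a and C4–C4a. Ring A and the furan are bought; ring B is the only ring made.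
- 8 ⇐ furan-3-carbaldehyde (asymmetric allylboration sets C1', cross-metathesis, esterification); 16 ⇐ 2,5-dimethoxyphenol (carbamate-directed ortho-silylation, triflation).

Key step: step 7

Assumption: the allylborane made from (+)-α-pinene is taken to add to the Si face of furan-3-carbaldehyde as it does with benzaldehyde, which gives the (S)-carbinol.

Remark on the target: naphthazarin 23 is drawn as its 2-substituted tautomer.

Remark on the cycloadduct: adduct 18 is expected as an unseparated mixture of its (1R,4S) and (1S,4R) bridgehead diastereomers, and the mixture is carried under the one number 18. The compound list draws the (1R,4S) form; the (1S,4R) form is CC(C)=CC[C@H](OC(=O)C=C(C)C)C1=C[C@H]2O[C@@H]1c1c(OC)ccc(OC)c12.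

**Route**

Step 1
Reactants: 1 furan-3-carbaldehyde; 2 (+)-B-allyldiisopinocampheylborane, (+)-Ipc2B(allyl), the reagent made from (+)-α-pinene by way of (−)-Ipc2BOMe
Product: 4 (S)-1-(furan-3-yl)but-3-en-1-ol, via borinate ester 3 (not isolated)
Conditions: (+)-Ipc2B(allyl), Et2O, −78 °C; then NaOH, H2O2, 0 °C to rt
Reagents that add atoms: (+)-B-allyldiisopinocampheylborane, C=CCB([C@@H]1C[C@@H]2C[C@H]([C@H]1C)C2(C)C)[C@@H]1C[C@@H]2C[C@H]([C@H]1C)C2(C)C
Why: Brown asymmetric allylboration through a closed chair transition state, in which the isopinocampheyl groups from (+)-α-pinene direct the allyl group to the Si face of an aryl-type aldehyde, should set the carbinol centre (the later C1') as (S).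

Step 2
Reactants: 4 (S)-1-(furan-3-yl)but-3-en-1-ol; 5 2-methylbut-2-ene
Product: 6 (S)-1-(furan-3-yl)-4-methylpent-3-en-1-ol
Conditions: second-generation Grubbs catalyst RuCl2(=CHPh)(H2IMes)(PCy3) (5 mol %), 2-methylbut-2-ene/CH2Cl2, rt
Reagents that add atoms: 2-methylbut-2-ene, CC=C(C)C
Why: Olefin cross-metathesis of the terminal alkene with 2-methylbut-2-ene in large excess transfers an isopropylidene unit and releases propene, a known way to turn an allyl into a prenyl group that tolerates the free alcohol and the furan and does not involve the stereocentre.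

Step 3
Reactants: 6 (S)-1-(furan-3-yl)-4-methylpent-3-en-1-ol; 7 3-methylbut-2-enoic acid
Product: 8 (S)-1-(furan-3-yl)-4-methylpent-3-en-1-yl 3-methylbut-2-enoate
Conditions: DCC, DMAP (cat.), CH2Cl2, 0 °C to rt
Reagents that add atoms: 3-methylbut-2-enoic acid, CC(C)=CC(=O)O
Why: Steglich esterification acylates the secondary alcohol without breaking its C–O bond, so (S) is retained, and carbodiimide activation avoids the vinylketene pathway by which the acid chloride with amine bases gives the deconjugated ester.

Step 4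
Reactants: 9 2,5-dimethoxyphenol
Product: 10 2,5-dimethoxyphenyl isopropylcarbamate
Conditions: iPrNCO, Et3N (cat.), CH2Cl2, rt
Reagents that add atoms: isopropyl isocyanate, CC(C)N=C=O
Why: Base-catalysed addition of the phenol to the isocyanate (carbamoylation) installs the N–H carbamate that serves as a removable directing group.

Step 5
Reactants: 10 2,5-dimethoxyphenyl isopropylcarbamate
Product: 14 3,6-dimethoxy-2-(trimethylsilyl)phenyl isopropylcarbamate, via N-silyl carbamate 11 (not isolated), via aryllithium 12 (not isolated), via C-silyl N-silyl carbamate 13 (not isolated)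
Conditions: TBSOTf, TMEDA, Et2O, 0 °C to rt; n-BuLi (2.2 equiv), TMEDA, −78 °C; TMSCl, −78 °C to rt; aq. NaHSO4
Reagents that add atoms: chlorotrimethylsilane, C[Si](C)(C)Cl
Why: Directed ortho-metalation, in which transient N-silylation makes the carbamate a strong directing group and the only free position ortho to it is also ortho to the C5 methoxy group, should lithiate that one carbon, which is silylated at −78 °C before an anionic ortho-Fries shift can occur, the N-silyl group being lost on acidic work-up.

Step 6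
Reactants: 14 3,6-dimethoxy-2-(trimethylsilyl)phenyl isopropylcarbamate
Product: 16 3,6-dimethoxy-2-(trimethylsilyl)phenyl trifluoromethanesulfonate, via silylphenol 15 (not isolated)
Conditions: DBU, Et2NH, MeCN, 40 °C; then PhNTf2, rt
Reagents that add atoms: N-phenylbis(trifluoromethanesulfonimide), O=S(=O)(N(c1ccccc1)S(=O)(=O)C(F)(F)F)C(F)(F)F
Why: DBU removes the carbamate N–H proton and the phenoxide leaves by E1cB elimination while diethylamine scavenges the isocyanate, and O-triflation of the phenoxide in the same pot means the protodesilylation-prone silylphenol is never handled.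

Step 7
Reactants: 8 (S)-1-(furan-3-yl)-4-methylpent-3-en-1-yl 3-methylbut-2-enoate; 16 3,6-dimethoxy-2-(trimethylsilyl)phenyl trifluoromethanesulfonate
Product: 18 (S)-1-[(1R,4S)-5,8-dimethoxy-1,4-dihydro-1,4-epoxynaphthalen-2-yl]-4-methylpent-3-en-1-yl 3-methylbut-2-enoate (one of its two bridgehead diastereomers is drawn), via 3,6-dimethoxybenzyne 17 (not isolated)
Conditions: CsF (3 equiv), MeCN, rt, 16 (1.5 equiv) added slowly
Reagents that add atoms: none
Why: Fluoride attacks the trimethylsilyl group of 16 and the resulting aryl anion expels the ortho triflate to give 3,6-dimethoxybenzyne 17 (Kobayashi aryne generation), which is trapped at once by the furan of 8 acting as a diene in a concerted [4+2] cycloaddition, the well-known aryne–furan Diels–Alder reaction. Ring B is closed by this intermolecular cycloaddition, which forms the C1–C8a and C4–C4a bonds in one event and leaves the furan oxygen as a one-atom bridge between C1 and C4. The two new bridgehead stereocentres are fixed relative to each other by the bicyclic frame, while the remote C1' centre gives no useful facial bias, so 18 should be obtained as a mixture of its (1R,4S) and (1S,4R) forms; this is harmless because both bridgeheads become sp2 carbons in step 8. Regioselectivity is not at stake, since 17 has a mirror plane through the midpoint of its triple bond and a 3-substituted furan can give only one constitutional isomer. The chemoselectivity needed, diene addition in preference to an ene reaction at the trisubstituted C3'=C4' alkene or attack on the ester, rests on the high diene reactivity of furans toward arynes and on the nearly neutral, anhydrous fluoride conditions at room temperature. C1' and the ester are not touched.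

Step 8
Reactants: 18 (S)-1-[(1R,4S)-5,8-dimethoxy-1,4-dihydro-1,4-epoxynaphthalen-2-yl]-4-methylpent-3-en-1-yl 3-methylbut-2-enoate, used as its unseparated mixture of bridgehead diastereomers
Product: 21 (S)-1-(5,8-dimethoxy-1,4-dioxo-1,4-dihydronaphthalen-2-yl)-4-methylpent-3-en-1-yl 3-methylbut-2-enoate, via 2-substituted 1-naphthol 19 (not isolated), via 3-substituted 1-naphthol 20 (not isolated)
Conditions: CF3CO2H (0.2 equiv), CH2Cl2, 0 °C, under argon; aq. NaHCO3 wash, solvent exchange; then (KSO3)2NO, KH2PO4, acetone/H2O, 0 °C to rt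
Reagents that add atoms: potassium nitrosodisulfonate (KSO3)2NO, [K+].[K+].[O]N(S(=O)(=O)[O-])S(=O)(=O)[O-]
Why: Acid-catalysed heterolysis of either bridge C–O bond gives a benzylic and allylic cation stabilised by the ortho-methoxy ring A, a 1,2-hydride shift and enolisation aromatise ring B to a 1-naphthol with a free para CH in both regioisomers, and Teuber oxidation at that para carbon converges both on one 1,4-quinone while C1' is left untouched.

Step 9
Reactants: 21 (S)-1-(5,8-dimethoxy-1,4-dioxo-1,4-dihydronaphthalen-2-yl)-4-methylpent-3-en-1-yl 3-methylbut-2-enoate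
Product: 23 alkannin β,β-dimethylacrylate [(S)-1-(5,8-dihydroxy-1,4-dioxo-1,4-dihydronaphthalen-2-yl)-4-methylpent-3-en-1-yl 3-methylbut-2-enoate], via diquinone 22 (not isolated)
Conditions: AgO, 6 M HNO3, 1,4-dioxane, rt, 5–10 min; then aq. Na2S2O4, CHCl3/H2O, rt
Reagents that add atoms: water, O
Why: Oxidative demethylation of the hydroquinone dimethyl ether ring A with AgO in nitric acid (aryl–oxygen cleavage, new oxygen from water) is strong enough for a quinone-deactivated ring and should give the naphthalene-1,4,5,8-tetraone, which Na2S2O4 reduces by two electrons to the naphthazarin without involving C1'.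

**Compound list**

1 | furan-3-carbaldehyde | O=Cc1ccoc1 | starting material
2 | (+)-B-allyldiisopinocampheylborane, (+)-Ipc2B(allyl), from (+)-α-pinene | C=CCB([C@@H]1C[C@@H]2C[C@H]([C@H]1C)C2(C)C)[C@@H]1C[C@@H]2C[C@H]([C@H]1C)C2(C)C | starting material
3 | (S)-1-(furan-3-yl)but-3-en-1-yl diisopinocampheylborinate | C=CC[C@H](OB([C@@H]1C[C@@H]2C[C@H]([C@H]1C)C2(C)C)[C@@H]1C[C@@H]2C[C@H]([C@H]1C)C2(C)C)c1ccoc1 | intermediate (not isolated)
4 | (S)-1-(furan-3-yl)but-3-en-1-ol | C=CC[C@H](O)c1ccoc1 | intermediate
5 | 2-methylbut-2-ene | CC=C(C)C | starting material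
6 | (S)-1-(furan-3-yl)-4-methylpent-3-en-1-ol | CC(C)=CC[C@H](O)c1ccoc1 | intermediate
7 | 3-methylbut-2-enoic acid | CC(C)=CC(=O)O | starting material
8 | (S)-1-(furan-3-yl)-4-methylpent-3-en-1-yl 3-methylbut-2-enoate | CC(C)=CC[C@H](OC(=O)C=C(C)C)c1ccoc1 | intermediate
9 | 2,5-dimethoxyphenol | COc1ccc(OC)c(O)c1 | starting material
10 | 2,5-dimethoxyphenyl isopropylcarbamate | COc1ccc(OC)c(OC(=O)NC(C)C)c1 | intermediate
11 | 2,5-dimethoxyphenyl N-(tert-butyldimethylsilyl)-N-isopropylcarbamate | COc1ccc(OC)c(OC(=O)N(C(C)C)[Si](C)(C)C(C)(C)C)c1 | intermediate (not isolated)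
12 | [2-({[tert-butyl(dimethyl)silyl](isopropyl)carbamoyl}oxy)-3,6-dimethoxyphenyl]lithium | COc1ccc(OC)c(OC(=O)N(C(C)C)[Si](C)(C)C(C)(C)C)c1[Li] | intermediate (not isolated)
13 | 3,6-dimethoxy-2-(trimethylsilyl)phenyl N-(tert-butyldimethylsilyl)-N-isopropylcarbamate | COc1ccc(OC)c(OC(=O)N(C(C)C)[Si](C)(C)C(C)(C)C)c1[Si](C)(C)C | intermediate (not isolated)
14 | 3,6-dimethoxy-2-(trimethylsilyl)phenyl isopropylcarbamate | COc1ccc(OC)c(OC(=O)NC(C)C)c1[Si](C)(C)C | intermediate
15 | 3,6-dimethoxy-2-(trimethylsilyl)phenol | COc1ccc(OC)c(O)c1[Si](C)(C)C | intermediate (not isolated)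
16 | 3,6-dimethoxy-2-(trimethylsilyl)phenyl trifluoromethanesulfonate | COc1ccc(OC)c(OS(=O)(=O)C(F)(F)F)c1[Si](C)(C)C | intermediate
17 | 3,6-dimethoxybenzyne (1,2-didehydro-3,6-dimethoxybenzene) | COC1=CC=C(OC)C#C1 | intermediate (not isolated)
18 | (S)-1-[(1R,4S)-5,8-dimethoxy-1,4-dihydro-1,4-epoxynaphthalen-2-yl]-4-methylpent-3-en-1-yl 3-methylbut-2-enoate (drawn form of the unseparated bridgehead-diastereomer mixture) | CC(C)=CC[C@H](OC(=O)C=C(C)C)C1=C[C@@H]2O[C@H]1c1c(OC)ccc(OC)c12 | intermediate
19 | (S)-1-(1-hydroxy-5,8-dimethoxynaphthalen-2-yl)-4-methylpent-3-en-1-yl 3-methylbut-2-enoate | CC(C)=CC[C@H](OC(=O)C=C(C)C)c1ccc2c(OC)ccc(OC)c2c1O | intermediate (not isolated)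
20 | (S)-1-(4-hydroxy-5,8-dimethoxynaphthalen-2-yl)-4-methylpent-3-en-1-yl 3-methylbut-2-enoate | CC(C)=CC[C@H](OC(=O)C=C(C)C)c1cc(O)c2c(OC)ccc(OC)c2c1 | intermediate (not isolated)
21 | (S)-1-(5,8-dimethoxy-1,4-dioxo-1,4-dihydronaphthalen-2-yl)-4-methylpent-3-en-1-yl 3-methylbut-2-enoate | CC(C)=CC[C@H](OC(=O)C=C(C)C)C1=CC(=O)c2c(OC)ccc(OC)c2C1=O | intermediate
22 | (S)-4-methyl-1-(1,4,5,8-tetraoxo-1,4,5,8-tetrahydronaphthalen-2-yl)pent-3-en-1-yl 3-methylbut-2-enoate | CC(C)=CC[C@H](OC(=O)C=C(C)C)C1=CC(=O)C2=C(C1=O)C(=O)C=CC2=O | intermediate (not isolated)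
23 | alkannin β,β-dimethylacrylate, (S)-1-(5,8-dihydroxy-1,4-dioxo-1,4-dihydronaphthalen-2-yl)-4-methylpent-3-en-1-yl 3-methylbut-2-enoate | CC(C)=CC[C@H](OC(=O)C=C(C)C)C1=CC(=O)c2c(O)ccc(O)c2C1=O | target

**Step count**

Total: 9 steps. Longest linear sequence: 6 steps (1, 2, 3, 7, 8, 9; the aryne branch 4, 5, 6, 7, 8, 9 is equally long).

**Steps most likely to fail**

1. Step 9. The second oxidation may stall on the quinone-deactivated ring A, or the trisubstituted alkene and the ester may be degraded by the oxidising acid before the diquinone is reduced. The fallback sets out from 21 and comes back at 23. The two methyl ethers, each peri to a quinone carbonyl, would be cleaved without any redox change by chelation-assisted Lewis-acid dealkylation with BCl3 (CH2Cl2, −78 °C to 0 °C, aqueous work-up). This passes through the mono-methyl ethers (S)-1-(5-hydroxy-8-methoxy-1,4-dioxo-1,4-dihydronaphthalen-2-yl)-4-methylpent-3-en-1-yl 3-methylbut-2-enoate F1 and (S)-1-(8-hydroxy-5-methoxy-1,4-dioxo-1,4-dihydronaphthalen-2-yl)-4-methylpent-3-en-1-yl 3-methylbut-2-enoate F2, which need not be separated because both give 23 on the second cleavage.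

2. Step 7. The aryne, generated beside a limiting and valuable furan, may be consumed by an ene reaction at the trisubstituted alkene or by the solvent before the furan traps it, and fluoride with adventitious hydroxide may cleave the ester. The fallback sets out from 6 and comes back at 18. Alcohol 6 would be silylated (TBSCl, imidazole, DMF) to the tert-butyldimethylsilyl ether F3. The same aryne 17 would then be generated without fluoride from 2,3-dibromo-1,4-dimethoxybenzene and n-BuLi (toluene, −78 °C to rt) in the presence of F3, which carries no ester and tolerates the organolithium. This should give the oxygen-bridged silyl ethers, the (1R,4S) adduct F4 and the (1S,4R) adduct F5. Bu4NF in THF would then release the (1R,4S) alcohol F6 and the (1S,4R) alcohol F7, and Steglich esterification of their mixture with 7 (DCC, DMAP) would give 18 as the same mixture of bridgehead diastereomers.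

3. Step 8. While the cation at C2 exists the C1' acyloxy group may participate or ionise, the 2-substituted naphthol 19 may lose the carboxylate by way of an ortho-quinone methide, and the trisubstituted alkene may be protonated; each process costs material or enantiopurity at C1'. The fallback sets out from 6 and comes back at 21, and introduces the ester only after ring B has reached the quinone level. The silyl ether F3 would undergo the cycloaddition of step 7 with 16 and CsF to give F4 and F5. Acid opening and Teuber oxidation as in step 8 would then lead through the 2-substituted naphthol silyl ether F8 and the 3-substituted naphthol silyl ether F9 to the quinone silyl ether F10. HF·pyridine in THF would free the alcohol 5,8-di-O-methylalkannin F11, and Steglich esterification with 7 would give 21.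

**Further compounds**

F1 | step 9 | (S)-1-(5-hydroxy-8-methoxy-1,4-dioxo-1,4-dihydronaphthalen-2-yl)-4-methylpent-3-en-1-yl 3-methylbut-2-enoate | CC(C)=CC[C@H](OC(=O)C=C(C)C)C1=CC(=O)c2c(O)ccc(OC)c2C1=O
F2 | step 9 | (S)-1-(8-hydroxy-5-methoxy-1,4-dioxo-1,4-dihydronaphthalen-2-yl)-4-methylpent-3-en-1-yl 3-methylbut-2-enoate | CC(C)=CC[C@H](OC(=O)C=C(C)C)C1=CC(=O)c2c(OC)ccc(O)c2C1=O
F3 | step 7 | (S)-tert-butyl{[1-(furan-3-yl)-4-methylpent-3-en-1-yl]oxy}dimethylsilane | CC(C)=CC[C@H](O[Si](C)(C)C(C)(C)C)c1ccoc1
F4 | step 7 | tert-butyl({(S)-1-[(1R,4S)-5,8-dimethoxy-1,4-dihydro-1,4-epoxynaphthalen-2-yl]-4-methylpent-3-en-1-yl}oxy)dimethylsilane | CC(C)=CC[C@H](O[Si](C)(C)C(C)(C)C)C1=C[C@@H]2O[C@H]1c1c(OC)ccc(OC)c12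
F5 | step 7 | tert-butyl({(S)-1-[(1S,4R)-5,8-dimethoxy-1,4-dihydro-1,4-epoxynaphthalen-2-yl]-4-methylpent-3-en-1-yl}oxy)dimethylsilane | CC(C)=CC[C@H](O[Si](C)(C)C(C)(C)C)C1=C[C@H]2O[C@@H]1c1c(OC)ccc(OC)c12
F6 | step 7 | (S)-1-[(1R,4S)-5,8-dimethoxy-1,4-dihydro-1,4-epoxynaphthalen-2-yl]-4-methylpent-3-en-1-ol | CC(C)=CC[C@H](O)C1=C[C@@H]2O[C@H]1c1c(OC)ccc(OC)c12
F7 | step 7 | (S)-1-[(1S,4R)-5,8-dimethoxy-1,4-dihydro-1,4-epoxynaphthalen-2-yl]-4-methylpent-3-en-1-ol | CC(C)=CC[C@H](O)C1=C[C@H]2O[C@@H]1c1c(OC)ccc(OC)c12
F8 | step 8 | (S)-2-{1-[(tert-butyldimethylsilyl)oxy]-4-methylpent-3-en-1-yl}-5,8-dimethoxynaphthalen-1-ol | CC(C)=CC[C@H](O[Si](C)(C)C(C)(C)C)c1ccc2c(OC)ccc(OC)c2c1O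
F9 | step 8 | (S)-3-{1-[(tert-butyldimethylsilyl)oxy]-4-methylpent-3-en-1-yl}-5,8-dimethoxynaphthalen-1-ol | CC(C)=CC[C@H](O[Si](C)(C)C(C)(C)C)c1cc(O)c2c(OC)ccc(OC)c2c1
F10 | step 8 | (S)-2-{1-[(tert-butyldimethylsilyl)oxy]-4-methylpent-3-en-1-yl}-5,8-dimethoxynaphthalene-1,4-dione | CC(C)=CC[C@H](O[Si](C)(C)C(C)(C)C)C1=CC(=O)c2c(OC)ccc(OC)c2C1=O
F11 | step 8 | (S)-2-(1-hydroxy-4-methylpent-3-en-1-yl)-5,8-dimethoxynaphthalene-1,4-dione | CC(C)=CC[C@H](O)C1=CC(=O)c2c(OC)ccc(OC)c2C1=O
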